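## Retrosynthetic overview

- The target is a flavonol. C3 (enol OH) and C4 (C=O) of ring C are the two carbons of an enolised 1,2-dione, so C3–C4 is cut to two aldehyde carbons: the formyl group on ring A (C4) and an α-aryloxy arylacetaldehyde (C3). A carbene-catalysed intramolecular crossed benzoin rejoins them and closes ring C, the only ring built (rings A and B are bought); the acyl anion is meant to form on the ring A aldehyde.
- The dialdehyde comes from the O1–C2 ether bond (ring A salicylaldehyde plus the α-bromo ester of MOM-protected methyl homovanillate) and a LiAlH4/Dess–Martin redox adjustment.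
- The ring A salicylaldehyde comes from 2,4,6-trihydroxybenzaldehyde: its formyl carbon is converted into the C8 oxygen (Baeyer–Villiger), and a new formyl group is placed ortho to the O1 hydroxyl.
- After ring closure: oxidation to the flavonol, debenzylation, 7-O-prenylation, MOM removal.

Key step: step 12

Remark: the target is achiral, so C2 and C3 of the intermediates are carried as racemates and erased in step 13; methyl homovanillate is used as the commercial form of the ring B acid.

## Route

Step 1
Reactants: 1 2,4,6-trihydroxybenzaldehyde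
Product: 2 2,4-bis(benzyloxy)-6-hydroxybenzaldehyde
Conditions: BnBr (2.05 equiv), K2CO3, DMF, 0 °C → rt
Reagents that add atoms: benzyl bromide, BrCc1ccccc1
Why: Williamson etherification in which the para hydroxyl and one ortho hydroxyl are alkylated, while the last ortho hydroxyl stays chelated to the formyl group and is left free at this stoichiometry.

Step 2
Reactants: 2 2,4-bis(benzyloxy)-6-hydroxybenzaldehyde
Product: 3 2,4-bis(benzyloxy)-6-(methoxymethoxy)benzaldehyde
Conditions: MOMCl, K2CO3, acetone, reflux
Reagents that add atoms: chloromethyl methyl ether, COCCl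
Why: Williamson-type alkylation of the chelated phenoxide with MOMCl masks the oxygen that will become O1 with a group orthogonal to the benzyl ethers.

Step 3
Reactants: 3 2,4-bis(benzyloxy)-6-(methoxymethoxy)benzaldehyde
Product: 5 2,4-bis(benzyloxy)-6-(methoxymethoxy)phenol, via aryl formate 4 (not isolated)
Conditions: mCPBA, CH2Cl2, 0 °C → rt; then K2CO3 (cat.), MeOH, rt
Reagents that add atoms: 3-chloroperoxybenzoic acid, OOC(=O)c1cccc(Cl)c1
Why: Baeyer–Villiger (Dakin-type) oxidation in which the electron-rich trialkoxyaryl group migrates in preference to hydrogen, and methanolysis of the aryl formate frees the phenol whose oxygen becomes the C8 oxygen.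

Step 4
Reactants: 5 2,4-bis(benzyloxy)-6-(methoxymethoxy)phenol
Product: 6 1,5-bis(benzyloxy)-2-methoxy-3-(methoxymethoxy)benzene
Conditions: MeI, K2CO3, DMF, rt
Reagents that add atoms: iodomethane, CI
Why: Williamson O-methylation of the only free phenol fixes the methoxy group between the benzyloxy group and the MOM-protected oxygen.

Step 5
Reactants: 6 1,5-bis(benzyloxy)-2-methoxy-3-(methoxymethoxy)benzene
Product: 7 3,5-bis(benzyloxy)-2-methoxyphenol
Conditions: HCl (2 M aq.), MeOH/THF, 50 °C
Reagents that add atoms: none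
Why: Acid-catalysed acetal solvolysis removes the MOM group, while benzyl and methyl aryl ethers are inert under these conditions.

Step 6
Reactants: 7 3,5-bis(benzyloxy)-2-methoxyphenol
Product: 8 4,6-bis(benzyloxy)-2-hydroxy-3-methoxybenzaldehyde
Conditions: MgCl2, Et3N, (CH2O)n, MeCN, reflux
Reagents that add atoms: paraformaldehyde (formaldehyde), C=O
Why: Magnesium phenoxide-directed ortho-formylation (Casnati–Skattebøl type) delivers formaldehyde to the single free ortho position, and the benzylic alkoxide formed is oxidised by a second formaldehyde through hydride transfer.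

Step 7
Reactants: 9 methyl homovanillate (methyl 2-(4-hydroxy-3-methoxyphenyl)acetate)
Product: 10 methyl 2-[3-methoxy-4-(methoxymethoxy)phenyl]acetate
Conditions: MOMCl, K2CO3, acetone, rt
Reagents that add atoms: chloromethyl methyl ether, COCCl
Why: Williamson-type MOM protection of the phenol, which is far more acidic than the ester α-position, proceeds without touching the ester.

Step 8
Reactants: 10 methyl 2-[3-methoxy-4-(methoxymethoxy)phenyl]acetate
Product: 12 methyl 2-bromo-2-[3-methoxy-4-(methoxymethoxy)phenyl]acetate (racemic), via lithium ester enolate 11 (not isolated)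
Conditions: LiN(SiMe3)2, THF, −78 °C; then added to NBS, THF, −78 °C
Reagents that add atoms: N-bromosuccinimide, BrN1C(=O)CCC1=O
Why: Electrophilic α-bromination of the pre-formed ester enolate, with inverse addition to limit proton exchange and dibromination, gives the racemic benzylic α-bromo ester.

Step 9
Reactants: 8 4,6-bis(benzyloxy)-2-hydroxy-3-methoxybenzaldehyde; 12 methyl 2-bromo-2-[3-methoxy-4-(methoxymethoxy)phenyl]acetate
Product: 13 methyl 2-[3,5-bis(benzyloxy)-2-formyl-6-methoxyphenoxy]-2-[3-methoxy-4-(methoxymethoxy)phenyl]acetate (racemic)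
Conditions: K2CO3, DMF, rt
Reagents that add atoms: none
Why: Williamson SN2 etherification in which the phenoxide of 8 displaces the activated α-bromide to form the O1–C2 bond (C2 racemic), the mild carbonate base at room temperature keeping the product away from a Rap–Stoermer-type aldol of its acidic C2–H onto the formyl group.

Step 10
Reactants: 13 methyl 2-[3,5-bis(benzyloxy)-2-formyl-6-methoxyphenoxy]-2-[3-methoxy-4-(methoxymethoxy)phenyl]acetate
Product: 14 2-[3,5-bis(benzyloxy)-2-(hydroxymethyl)-6-methoxyphenoxy]-2-[3-methoxy-4-(methoxymethoxy)phenyl]ethan-1-ol (racemic)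
Conditions: LiAlH4, THF, 0 °C; Rochelle salt work-up
Reagents that add atoms: none
Why: Hydride reduction with LiAlH4 takes the ester and the aldehyde to the primary alcohols in one operation, and benzyl, MOM and aryl ethers are inert.

Step 11
Reactants: 14 2-[3,5-bis(benzyloxy)-2-(hydroxymethyl)-6-methoxyphenoxy]-2-[3-methoxy-4-(methoxymethoxy)phenyl]ethan-1-ol
Product: 15 2-[3,5-bis(benzyloxy)-2-formyl-6-methoxyphenoxy]-2-[3-methoxy-4-(methoxymethoxy)phenyl]acetaldehyde (racemic)
Conditions: Dess–Martin periodinane (2.6 equiv), pyridine, CH2Cl2, 0 °C → rt; crude product used at once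
Reagents that add atoms: none
Why: Dess–Martin oxidation under pyridine buffering converts both primary alcohols to aldehydes without acid or strong base, which protects the MOM acetal and the enolisable C2–H.

Step 12
Reactants: 15 2-[3,5-bis(benzyloxy)-2-formyl-6-methoxyphenoxy]-2-[3-methoxy-4-(methoxymethoxy)phenyl]acetaldehyde
Product: 16 rac-(2R,3R)-5,7-bis(benzyloxy)-3-hydroxy-8-methoxy-2-[3-methoxy-4-(methoxymethoxy)phenyl]chroman-4-one (2,3-trans)
Conditions: 3-benzyl-5-(2-hydroxyethyl)-4-methylthiazolium chloride (20 mol%), DBU (18 mol%), t-BuOH/THF, 0.01 M, 40 °C, Ar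
Reagents that add atoms: none
Why: The thiazol-2-ylidene adds to the ring A aldehyde, and deprotonation of the adduct gives the Breslow intermediate (acyl anion equivalent at C4), which attacks the tethered aldehyde carbon C3 in a 6-exo-trig closure that forms C3–C4 and ring C; proton transfer and loss of the carbene release the 3-hydroxychroman-4-one directly. The closest known reaction is the thiazolium- or triazolium-catalysed intramolecular crossed benzoin of 2-(2-oxoalkoxy)benzaldehydes to 3-hydroxychroman-4-ones, here with an aldehyde in place of the ketone acceptor. The new stereocentre C3 is under thermodynamic control, because C3–H lies α to the ketone and equilibrates under the basic conditions, so the 2,3-trans isomer with both substituents equatorial should dominate; this is immaterial, since step 13 removes both centres. The selectivity that matters is the site of acyl anion formation: a Breslow intermediate on the aliphatic aldehyde (C3) would carry the ring A aryloxide in the β-position and could expel it, so the acyl anion has to form on ring A. This should be favoured by the more acidic benzylic carbene adduct of the aromatic aldehyde, by the α-branching of the aliphatic aldehyde and by the small thiazolylidene, which is expected to take the aromatic aldehyde as donor more readily than an N-aryl triazolylidene would; this is not secured by the substrate and is the main risk of the route. High dilution and the six-membered transition state suppress intermolecular benzoin coupling.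

Step 13
Reactants: 16 rac-(2R,3R)-5,7-bis(benzyloxy)-3-hydroxy-8-methoxy-2-[3-methoxy-4-(methoxymethoxy)phenyl]chroman-4-one
Product: 18 5,7-bis(benzyloxy)-3-hydroxy-8-methoxy-2-[3-methoxy-4-(methoxymethoxy)phenyl]-4H-chromen-4-one, via chromane-3,4-dione 17 (not isolated)
Conditions: Dess–Martin periodinane (1.2 equiv), pyridine, CH2Cl2, 0 °C → rt
Reagents that add atoms: none
Why: Dess–Martin oxidation of the α-ketol gives the 3,4-dione, which enolises at once towards C2 to the aromatic 3-hydroxychromone, so that either acyloin regioisomer or diastereomer from step 12 converges on the same flavonol.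

Step 14
Reactants: 18 5,7-bis(benzyloxy)-3-hydroxy-8-methoxy-2-[3-methoxy-4-(methoxymethoxy)phenyl]-4H-chromen-4-one
Product: 19 3,5,7-trihydroxy-8-methoxy-2-[3-methoxy-4-(methoxymethoxy)phenyl]-4H-chromen-4-one
Conditions: H2 (1 atm), 10% Pd/C, EtOAc/MeOH, rt
Reagents that add atoms: none
Why: Catalytic hydrogenolysis cleaves the two benzyl aryl ethers, while the MOM acetal, the methyl ethers and the conjugated C2=C3 bond of the flavonol are expected to persist.

Step 15
Reactants: 19 3,5,7-trihydroxy-8-methoxy-2-[3-methoxy-4-(methoxymethoxy)phenyl]-4H-chromen-4-one; 20 prenyl bromide (1-bromo-3-methylbut-2-ene)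
Product: 21 3,5-dihydroxy-8-methoxy-2-[3-methoxy-4-(methoxymethoxy)phenyl]-7-[(3-methylbut-2-en-1-yl)oxy]-4H-chromen-4-one
Conditions: 20 (1.05 equiv), K2CO3 (1.1 equiv), DMF, 0 °C → rt
Reagents that add atoms: none
Why: Williamson etherification under acidity control, in which one equivalent of carbonate deprotonates only the 7-hydroxyl (para to the C4 carbonyl and the most acidic), whereas the 5-hydroxyl is locked in a chelate and the 3-hydroxyl is a weaker acid.

Step 16
Reactants: 21 3,5-dihydroxy-8-methoxy-2-[3-methoxy-4-(methoxymethoxy)phenyl]-7-[(3-methylbut-2-en-1-yl)oxy]-4H-chromen-4-one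
Product: 23 3,5-dihydroxy-2-(4-hydroxy-3-methoxyphenyl)-8-methoxy-7-[(3-methylbut-2-en-1-yl)oxy]-4H-chromen-4-one, via 4′-O-trimethylsilyl ether 22 (not isolated)
Conditions: Me3SiOTf, 2,2′-bipyridyl, MeCN, 0 °C → rt; then H2O
Reagents that add atoms: none
Why: Lewis-acid acetal cleavage in which the silyl triflate–bipyridyl pair converts the aryl MOM ether into the aryl silyl ether and a pyridinium salt under aprotic conditions that the acid-labile prenyl ether should tolerate, and water then hydrolyses the silyl ether.

## Compound list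

1 | 2,4,6-trihydroxybenzaldehyde | O=Cc1c(O)cc(O)cc1O | starting material
2 | 2,4-bis(benzyloxy)-6-hydroxybenzaldehyde | O=Cc1c(O)cc(OCc2ccccc2)cc1OCc1ccccc1 | intermediate
3 | 2,4-bis(benzyloxy)-6-(methoxymethoxy)benzaldehyde | O=Cc1c(OCc2ccccc2)cc(OCc2ccccc2)cc1OCOC | intermediate
4 | 2,4-bis(benzyloxy)-6-(methoxymethoxy)phenyl formate (not isolated) | O=COc1c(OCc2ccccc2)cc(OCc2ccccc2)cc1OCOC | intermediate
5 | 2,4-bis(benzyloxy)-6-(methoxymethoxy)phenol | Oc1c(OCc2ccccc2)cc(OCc2ccccc2)cc1OCOC | intermediate
6 | 1,5-bis(benzyloxy)-2-methoxy-3-(methoxymethoxy)benzene | COc1c(OCc2ccccc2)cc(OCc2ccccc2)cc1OCOC | intermediate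
7 | 3,5-bis(benzyloxy)-2-methoxyphenol | COc1c(O)cc(OCc2ccccc2)cc1OCc1ccccc1 | intermediate
8 | 4,6-bis(benzyloxy)-2-hydroxy-3-methoxybenzaldehyde | COc1c(O)c(C=O)c(OCc2ccccc2)cc1OCc1ccccc1 | intermediate
9 | methyl homovanillate | COC(=O)Cc1ccc(O)c(OC)c1 | starting material
10 | methyl 2-[3-methoxy-4-(methoxymethoxy)phenyl]acetate | COCOc1ccc(CC(=O)OC)cc1OC | intermediate
11 | lithium enolate of 10 (not isolated) | [Li+].COC([O-])=Cc1ccc(OCOC)c(OC)c1 | intermediate
12 | methyl 2-bromo-2-[3-methoxy-4-(methoxymethoxy)phenyl]acetate (racemic) | COCOc1ccc(C(Br)C(=O)OC)cc1OC | intermediate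
13 | methyl 2-[3,5-bis(benzyloxy)-2-formyl-6-methoxyphenoxy]-2-[3-methoxy-4-(methoxymethoxy)phenyl]acetate (racemic) | COCOc1ccc(C(Oc2c(OC)c(OCc3ccccc3)cc(OCc3ccccc3)c2C=O)C(=O)OC)cc1OC | intermediate
14 | 2-[3,5-bis(benzyloxy)-2-(hydroxymethyl)-6-methoxyphenoxy]-2-[3-methoxy-4-(methoxymethoxy)phenyl]ethan-1-ol (racemic) | COCOc1ccc(C(CO)Oc2c(OC)c(OCc3ccccc3)cc(OCc3ccccc3)c2CO)cc1OC | intermediate
15 | 2-[3,5-bis(benzyloxy)-2-formyl-6-methoxyphenoxy]-2-[3-methoxy-4-(methoxymethoxy)phenyl]acetaldehyde (racemic) | COCOc1ccc(C(C=O)Oc2c(OC)c(OCc3ccccc3)cc(OCc3ccccc3)c2C=O)cc1OC | intermediate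
16 | rac-(2R,3R)-5,7-bis(benzyloxy)-3-hydroxy-8-methoxy-2-[3-methoxy-4-(methoxymethoxy)phenyl]chroman-4-one (2,3-trans, one enantiomer drawn) | COCOc1ccc([C@@H]2[C@H](C(=O)c3c(OCc4ccccc4)cc(OCc4ccccc4)c(OC)c3O2)O)cc1OC | intermediate
17 | 5,7-bis(benzyloxy)-8-methoxy-2-[3-methoxy-4-(methoxymethoxy)phenyl]chromane-3,4-dione (racemic, not isolated) | COCOc1ccc(C2Oc3c(OC)c(OCc4ccccc4)cc(OCc4ccccc4)c3C(=O)C2=O)cc1OC | intermediate
18 | 5,7-bis(benzyloxy)-3-hydroxy-8-methoxy-2-[3-methoxy-4-(methoxymethoxy)phenyl]-4H-chromen-4-one | COCOc1ccc(-c2oc3c(OC)c(OCc4ccccc4)cc(OCc4ccccc4)c3c(=O)c2O)cc1OC | intermediate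
19 | 3,5,7-trihydroxy-8-methoxy-2-[3-methoxy-4-(methoxymethoxy)phenyl]-4H-chromen-4-one | COCOc1ccc(-c2oc3c(OC)c(O)cc(O)c3c(=O)c2O)cc1OC | intermediate
20 | prenyl bromide | CC(C)=CCBr | starting material
21 | 3,5-dihydroxy-8-methoxy-2-[3-methoxy-4-(methoxymethoxy)phenyl]-7-[(3-methylbut-2-en-1-yl)oxy]-4H-chromen-4-one | COCOc1ccc(-c2oc3c(OC)c(OCC=C(C)C)cc(O)c3c(=O)c2O)cc1OC | intermediate
22 | 4′-O-trimethylsilyl ether of 23 (3- and 5-hydroxyls possibly silylated as well; not isolated) | COc1cc(-c2oc3c(OC)c(OCC=C(C)C)cc(O)c3c(=O)c2O)ccc1O[Si](C)(C)C | intermediate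
23 | 3,5-dihydroxy-2-(4-hydroxy-3-methoxyphenyl)-8-methoxy-7-[(3-methylbut-2-en-1-yl)oxy]-4H-chromen-4-one | COc1cc(-c2oc3c(OC)c(OCC=C(C)C)cc(O)c3c(=O)c2O)ccc1O | target

## Step count and risks

Total steps: 16. Longest linear sequence: 14 steps (steps 1–6, then 9–16).

The three steps most likely to fail:

1. Step 12 (key step). The carbene may form its acyl anion equivalent on the aliphatic aldehyde instead of the ring A aldehyde. That intermediate can expel the ring A aryloxide (cleavage of O1–C2), and re-acylation and aldol condensation of the fragments would lead towards an aryl ester or a 3-arylcoumarin. Base-induced enolisation at C2 and intermolecular benzoin coupling are lesser drains. Fallback (reductive coupling of the same two carbons instead of redox-neutral umpolung): dialdehyde 15 is treated with SmI2 in THF/t-BuOH at −78 °C. The aromatic aldehyde is reduced first to its ketyl, which adds to the neighbouring aldehyde (intramolecular pinacol coupling) to give 5,7-bis(benzyloxy)-8-methoxy-2-[3-methoxy-4-(methoxymethoxy)phenyl]chromane-3,4-diol F1 as a diastereomer mixture. IBX in DMSO at rt then oxidises both hydroxyls without glycol cleavage to dione 17, which enolises to 18, where the route resumes at step 14.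

2. Step 15. Alkylation may not stop at the 7-oxygen: the 3-hydroxyl may be alkylated as well, either in competition or once the 7-phenoxide is consumed. Fallback (prenylation before the acidic enol exists): 16 is hydrogenolysed (H2, Pd/C, EtOAc) to rac-(2R,3R)-3,5,7-trihydroxy-8-methoxy-2-[3-methoxy-4-(methoxymethoxy)phenyl]chroman-4-one F2. Its 3-hydroxyl is an ordinary secondary alcohol and its 5-hydroxyl is chelated, so 20 with K2CO3 in acetone under argon should alkylate only O7, giving rac-(2R,3R)-3,5-dihydroxy-8-methoxy-2-[3-methoxy-4-(methoxymethoxy)phenyl]-7-[(3-methylbut-2-en-1-yl)oxy]chroman-4-one F3. The α-ketol of F3 is then oxidised with air and K2CO3 in DMF (autoxidation through the enediolate) to 21, where the route resumes at step 16.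

3. Step 16. The allylic C–O bond at O7 may ionise under the Lewis acidic conditions (loss of the prenyl group), or the acetal cleavage may stay incomplete. Fallback (the MOM group is removed before the prenyl group is put on, and the 7-hydroxyl is singled out through acetates): 19 is heated with HCl in MeOH to 3,5,7-trihydroxy-2-(4-hydroxy-3-methoxyphenyl)-8-methoxy-4H-chromen-4-one F4. Ac2O, pyridine and DMAP give the 3,5,7,4′-tetraacetate F5. PhSH and imidazole in N-methylpyrrolidone at 0 °C cleave the most labile 7-acetate selectively to the 3,5,4′-triacetate with free 7-hydroxyl F6. Compound 20 and K2CO3 in acetone give the 7-prenyl ether triacetate F7, and K2CO3 in MeOH at rt removes the three acetates to give target 23.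

## Further compounds

F1 | step 12 | 5,7-bis(benzyloxy)-8-methoxy-2-[3-methoxy-4-(methoxymethoxy)phenyl]chromane-3,4-diol (racemic diastereomer mixture) | COCOc1ccc(C2Oc3c(OC)c(OCc4ccccc4)cc(OCc4ccccc4)c3C(O)C2O)cc1OC
F2 | step 15 | rac-(2R,3R)-3,5,7-trihydroxy-8-methoxy-2-[3-methoxy-4-(methoxymethoxy)phenyl]chroman-4-one | COCOc1ccc([C@@H]2[C@H](C(=O)c3c(O)cc(O)c(OC)c3O2)O)cc1OC
F3 | step 15 | rac-(2R,3R)-3,5-dihydroxy-8-methoxy-2-[3-methoxy-4-(methoxymethoxy)phenyl]-7-[(3-methylbut-2-en-1-yl)oxy]chroman-4-one | COCOc1ccc([C@@H]2[C@H](C(=O)c3c(O)cc(OCC=C(C)C)c(OC)c3O2)O)cc1OC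
F4 | step 16 | 3,5,7-trihydroxy-2-(4-hydroxy-3-methoxyphenyl)-8-methoxy-4H-chromen-4-one | COc1cc(-c2oc3c(OC)c(O)cc(O)c3c(=O)c2O)ccc1O
F5 | step 16 | 3,5,7-triacetoxy-2-(4-acetoxy-3-methoxyphenyl)-8-methoxy-4H-chromen-4-one | COc1cc(-c2oc3c(OC)c(OC(C)=O)cc(OC(C)=O)c3c(=O)c2OC(C)=O)ccc1OC(C)=O
F6 | step 16 | 3,5-diacetoxy-2-(4-acetoxy-3-methoxyphenyl)-7-hydroxy-8-methoxy-4H-chromen-4-one | COc1cc(-c2oc3c(OC)c(O)cc(OC(C)=O)c3c(=O)c2OC(C)=O)ccc1OC(C)=O
F7 | step 16 | 3,5-diacetoxy-2-(4-acetoxy-3-methoxyphenyl)-8-methoxy-7-[(3-methylbut-2-en-1-yl)oxy]-4H-chromen-4-one | COc1cc(-c2oc3c(OC)c(OCC=C(C)C)cc(OC(C)=O)c3c(=O)c2OC(C)=O)ccc1OC(C)=O
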